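**Retrosynthetic overview**
1. Last bond: the ester C–O between the primary alcohol of lactone diol 30 and acrylic acid 16; all silicon groups are removed in one final fluoride step.
2. Lactone half: the seven-membered lactone is closed by a new regioselective crossed Tishchenko reaction of dialdehyde 28. Dialdehyde 28 comes from ozonolysis of a sacrificial ring B in a cis-fused bicyclic diene ester, which fixes the cis ring fusion and the alkene geometry.
3. That bicycle comes from a Diels–Alder reaction of (S)-cryptone (ring A) with Rawal's diene, anti to isopropyl, followed by convex-face hydroxymethylation of the ketone.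
4. Acid half: (R)-cryptone, hydroxymethylation and oxidative transposition, Luche reduction to the trans allylic carbonate, stereoinvertive palladium allyl–alkynyl coupling (cis), then syn-hydrostannation and carboxylation.
5. Ring order: ring A of each half (organocatalytic Robinson annulation), ring B (cycloaddition), ring B cleaved, seven-membered lactone, ester union.

Assumption: the SMILES is taken literally, so isopropyl and side chain are cis on the cyclohexene of the acyl half and trans on the lactone half; the two halves therefore come from enantiomeric cryptones.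

**Acid half**

Step 1
Reactants: 1 isovaleraldehyde (3-methylbutanal); 2 methyl vinyl ketone (but-3-en-2-one)
Product: 4 (4R)-4-(propan-2-yl)cyclohex-2-en-1-one [(R)-cryptone], via (2R)-5-oxo-2-(propan-2-yl)hexanal 3 (not isolated)
Conditions: (R)-2-[methoxy(diphenyl)methyl]pyrrolidine (5 mol %), ethyl 3,4-dihydroxybenzoate (20 mol %), neat, 4 °C; then LiOH (cat.), iPrOH, rt
Reagents that add atoms: none
Why: Enamine-catalysed Michael addition in which the diphenyl(methoxy)methyl group shields one enamine face and sets the (R) centre, followed by intramolecular aldol condensation (organocatalytic Robinson annulation).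

Step 2
Reactants: 4 (R)-cryptone
Product: 5 (4R)-1-(hydroxymethyl)-4-(propan-2-yl)cyclohex-2-en-1-ol (both C1 epimers)
Conditions: Bu3SnCH2OH, nBuLi (2 equiv), THF, −78 → −20 °C; then 4, −78 °C; H2O
Reagents that add atoms: (tributylstannyl)methanol, CCCC[Sn](CCCC)(CCCC)CO
Why: 1,2-Addition of dilithiated methanol (hydroxymethyl anion equivalent made by tin–lithium exchange) to the enone carbonyl; the new carbinol centre forms as a mixture that is erased in step 4.

Step 3
Reactants: 5 diol
Product: 6 (4R)-1-({[tert-butyl(dimethyl)silyl]oxy}methyl)-4-(propan-2-yl)cyclohex-2-en-1-ol (both C1 epimers)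
Conditions: TBSCl, imidazole, CH2Cl2, 0 °C
Reagents that add atoms: tert-butyl(chloro)dimethylsilane (TBSCl), CC(C)(C)[Si](C)(C)Cl
Why: Selective silylation of the primary over the tertiary alcohol.

Step 4
Reactants: 6 tertiary allylic alcohol
Product: 7 (6R)-3-({[tert-butyl(dimethyl)silyl]oxy}methyl)-6-(propan-2-yl)cyclohex-2-en-1-one
Conditions: [C5H5NH][CrO3Cl] (pyridinium chlorochromate), NaOAc, 4 Å sieves, CH2Cl2, rt
Reagents that add atoms: pyridinium chlorochromate, [O-][Cr](=O)(=O)Cl.c1cc[nH+]cc1
Why: Dauben–Babler oxidative 1,3-transposition ([3,3] shift of the tertiary allylic chromate ester, then oxidation) gives the same enone from either C1 epimer and leaves the isopropyl centre untouched under buffered conditions.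

Step 5
Reactants: 7 enone
Product: 8 (1R,6R)-3-({[tert-butyl(dimethyl)silyl]oxy}methyl)-6-(propan-2-yl)cyclohex-2-en-1-ol (hydroxyl trans to isopropyl)
Conditions: NaBH4, CeCl3·7H2O, MeOH, −78 °C
Reagents that add atoms: none
Why: Luche 1,2-reduction; axial hydride delivery to the half-chair with equatorial isopropyl gives the pseudo-equatorial (1R) alcohol trans to isopropyl (the minor cis epimer is removed by chromatography).

Step 6
Reactants: 8 trans allylic alcohol
Product: 9 methyl (1R,6R)-3-({[tert-butyl(dimethyl)silyl]oxy}methyl)-6-(propan-2-yl)cyclohex-2-en-1-yl carbonate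
Conditions: ClCO2Me, pyridine, CH2Cl2, 0 °C
Reagents that add atoms: methyl chloroformate, COC(=O)Cl
Why: O-Acylation gives an ionisable allylic carbonate with retention at carbon.

Step 7
Reactants: 9 allylic carbonate; 10 tert-butyl(dimethyl)(prop-2-yn-1-yloxy)silane
Product: 13 tert-butyl({(3S,4R)-3-[3-({tert-butyl(dimethyl)silyl}oxy)prop-1-yn-1-yl]-4-(propan-2-yl)cyclohex-1-en-1-yl}methoxy)dimethylsilane (alkynyl cis to isopropyl), via LiC≡CCH2OTBS 11 (not isolated), via ClZnC≡CCH2OTBS 12 (not isolated)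
Conditions: 10, nBuLi, THF, −78 °C; ZnCl2, 0 °C; then 9, Pd(PPh3)4 (5 mol %), THF, 25–45 °C
Reagents that add atoms: none
Why: Negishi-type allyl–alkynyl cross-coupling: zerovalent palladium ionises the carbonate anti to the leaving group, the alkynyl group is transferred to palladium and delivered from the metal face to the less substituted allyl terminus, so net inversion places the alkyne cis to isopropyl (new centre 3S).

Step 8
Reactants: 13 enyne
Product: 14 tributyl{(1E)-3-{[tert-butyl(dimethyl)silyl]oxy}-1-[(1S,6R)-3-({[tert-butyl(dimethyl)silyl]oxy}methyl)-6-(propan-2-yl)cyclohex-2-en-1-yl]prop-1-en-2-yl}stannane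
Conditions: Bu3SnH, PdCl2(PPh3)2 (2 mol %), THF, 0 °C → rt
Reagents that add atoms: tributylstannane, CCCC[SnH](CCCC)CCCC
Why: Palladium-catalysed syn-hydrostannation; tin goes to the less hindered alkyne carbon next to CH2OSi and hydrogen to the ring side, which fixes the ring cis to CH2O across the new double bond.

Step 9
Reactants: 14 alkenylstannane
Product: 16 (2E)-2-({[tert-butyl(dimethyl)silyl]oxy}methyl)-3-[(1S,6R)-3-({[tert-butyl(dimethyl)silyl]oxy}methyl)-6-(propan-2-yl)cyclohex-2-en-1-yl]prop-2-enoic acid, via alkenyllithium 15 (not isolated)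
Conditions: MeLi, THF, −78 → −40 °C; CO2, −78 °C; dilute HCl
Reagents that add atoms: carbon dioxide, O=C=O
Why: Tin–lithium exchange and carboxylation of the alkenyllithium both proceed with retention of double-bond geometry and give the (2E) acid.

**Lactone half**

Step 10
Reactants: 1 isovaleraldehyde; 2 methyl vinyl ketone
Product: 18 (4S)-4-(propan-2-yl)cyclohex-2-en-1-one [(S)-cryptone], via (2S)-5-oxo-2-(propan-2-yl)hexanal 17 (not isolated)
Conditions: (S)-2-[methoxy(diphenyl)methyl]pyrrolidine (5 mol %), ethyl 3,4-dihydroxybenzoate (20 mol %), neat, 4 °C; then LiOH (cat.), iPrOH, rt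
Reagents that add atoms: none
Why: Same enamine Michael addition and aldol condensation as step 1 with the enantiomeric catalyst, which sets the (S) centre.

Step 11
Reactants: 18 (S)-cryptone; 19 Rawal's diene (1E)-3-{[tert-butyl(dimethyl)silyl]oxy}-N,N-dimethylbuta-1,3-dien-1-amine
Product: 20 (4S,4aS,8S,8aR)-6-{[tert-butyl(dimethyl)silyl]oxy}-8-(dimethylamino)-4-(propan-2-yl)-3,4,4a,5,8,8a-hexahydronaphthalen-1(2H)-one
Conditions: toluene, 90 °C, sealed tube
Reagents that add atoms: none
Why: Diels–Alder cycloaddition: the aminosiloxy diene adds suprafacially (cis ring fusion) and endo to the enone face opposite the 4-isopropyl group, with its amino terminus bonding to the α-carbon, which sets C4a and C8a.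

Step 12
Reactants: 20 cycloadduct
Product: 22 (4aS,5R,8S,8aS)-5-hydroxy-5-(hydroxymethyl)-8-(propan-2-yl)-4a,5,6,7,8,8a-hexahydronaphthalen-2(1H)-one, via amino silyl enol ether diol 21 (not isolated)
Conditions: Bu3SnCH2OH, nBuLi (2 equiv), THF, −78 → −20 °C; then 20, −78 → 0 °C; then 1 M HCl, THF, 0 °C
Reagents that add atoms: (tributylstannyl)methanol, CCCC[Sn](CCCC)(CCCC)CO
Why: 1,2-Addition of dilithiated methanol to the ketone from the convex face, anti to the neighbouring ring-fusion bond of ring B, sets the carbinol centre (CH2OH anti and OH syn to that bond); acid then hydrolyses the silyl enol ether and eliminates dimethylamine to the enone.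

Step 13
Reactants: 22 enone diol
Product: 23 acetonide of 22 (2,2-dimethyl-1,3-dioxolane spiro at C5; stereocentres as in 22)
Conditions: Me2C(OMe)2, PPTS (cat.), acetone, rt
Reagents that add atoms: 2,2-dimethoxypropane, COC(C)(C)OC
Why: Acetal exchange ties the tertiary and primary hydroxyls into a dioxolane.

Step 14
Reactants: 23 enone acetonide
Product: 25 cross-conjugated dienyl triflate (2-trifloxy-4a,5,6,7,8,8a-hexahydronaphthalene with C1=C2 and C3=C4; stereocentres as in 23), via lithium dienolate 24 (not isolated)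
Conditions: LiN(iPr)2, THF, −78 °C; PhNTf2, −78 → 0 °C; aq NH4Cl
Reagents that add atoms: N-phenylbis(trifluoromethanesulfonimide), FC(F)(F)S(=O)(=O)N(c1ccccc1)S(=O)(=O)C(F)(F)F
Why: Kinetic α′-deprotonation of the enone gives the cross-conjugated enolate, which is trapped on oxygen (enol triflate formation).

Step 15
Reactants: 25 dienyl triflate
Product: 26 2-(trimethylsilyl)ethyl diene ester (ester on C2 of the 4a,5,6,7,8,8a-hexahydronaphthalene; stereocentres as in 23)
Conditions: Pd(OAc)2 (5 mol %), PPh3 (10 mol %), CO (1 atm), Me3SiCH2CH2OH, Et3N, DMF, 50 °C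
Reagents that add atoms: carbon monoxide, [C-]#[O+]; 2-(trimethylsilyl)ethanol, C[Si](C)(C)CCO
Why: Palladium-catalysed alkoxycarbonylation of the alkenyl triflate (oxidative addition, CO insertion, alcoholysis).

Step 16
Reactants: 26 diene ester
Product: 28 dialdehyde 2-(trimethylsilyl)ethyl (2E)-2-formyl-3-[6-formyl-2,2-dimethyl-8-(propan-2-yl)-1,3-dioxaspiro[4.5]decan-7-yl]prop-2-enoate (ring cis to CHO across C=C; stereocentres as in 23), via ozonide 27 (not isolated)
Conditions: O3, CH2Cl2, Sudan red 7B indicator, −78 °C; then PPh3, −78 °C → rt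
Reagents that add atoms: ozone, [O-][O+]=O
Why: Ozonolysis with reductive work-up cleaves the electron-richer disubstituted C3=C4 bond and spares the ester-bearing double bond, whose geometry is inherited from ring B.

Step 17
Reactants: 28 dialdehyde
Product: 29 acetonide-protected cis-fused seven-membered lactone (2-(trimethylsilyl)ethyl ester; stereocentres as in 30)
Conditions: Al(OiPr)3 (10 mol %), toluene (0.01 M), 25–40 °C
Reagents that add atoms: none
Why: Proposed new method: an Al(OiPr)3 hydride shuttle should convert the unsymmetrical dialdehyde into a single lactone, because the saturated aldehyde is the one captured as a lactol aluminate by the neighbouring alkoxide and so acts as hydride donor, while the free conjugated 2-formylacrylate aldehyde is the acceptor in a six-membered Meerwein–Ponndorf–Verley transition state that cannot deliver hydride in a conjugate sense, and the cis ring fusion together with the ring-derived alkene geometry holds the CH2O arm next to the acyl carbon so the seven-membered ring closes intramolecularly without touching the stereocentres; the closest known reactions are the Al(OR)3 Tishchenko dimerisation of aldehydes, the Tishchenko lactonisation of symmetrical dialdehydes and the Evans–Tishchenko reduction, none of which has been used for a regioselective crossed ring closure of a saturated aldehyde onto a 2-formylacrylate.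

Step 18
Reactants: 29 lactone acetonide
Product: 30 2-(trimethylsilyl)ethyl (5aR,6S,9R,9aS)-9-hydroxy-9-(hydroxymethyl)-1-oxo-6-(propan-2-yl)-1,3,5a,6,7,8,9,9a-octahydro-2-benzoxepine-4-carboxylate
Conditions: AcOH/THF/H2O (3:1:1), 35 °C; used at once
Reagents that add atoms: none
Why: Mild acid hydrolysis of the dioxolane frees the diol without touching the lactone, the silylethyl ester or the stereocentres.

**Union and deprotection**

Step 19
Reactants: 30 lactone diol; 16 acid
Product: 31 2-(trimethylsilyl)ethyl (5aR,6S,9R,9aS)-9-{[((2E)-2-({[tert-butyl(dimethyl)silyl]oxy}methyl)-3-[(1S,6R)-3-({[tert-butyl(dimethyl)silyl]oxy}methyl)-6-(propan-2-yl)cyclohex-2-en-1-yl]prop-2-enoyl)oxy]methyl}-9-hydroxy-1-oxo-6-(propan-2-yl)-1,3,5a,6,7,8,9,9a-octahydro-2-benzoxepine-4-carboxylate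
Conditions: 2-methyl-6-nitrobenzoic anhydride (MNBA), DMAP, Et3N, CH2Cl2, rt
Reagents that add atoms: none
Why: Shiina mixed-anhydride esterification acylates the primary alcohol only, since the tertiary alcohol is too hindered to react.

Step 20
Reactants: 31 protected ester
Product: 32 target, (5aR,6S,9R,9aS)-9-hydroxy-9-{[((2E)-2-(hydroxymethyl)-3-[(1S,6R)-3-(hydroxymethyl)-6-(propan-2-yl)cyclohex-2-en-1-yl]prop-2-enoyl)oxy]methyl}-1-oxo-6-(propan-2-yl)-1,3,5a,6,7,8,9,9a-octahydro-2-benzoxepine-4-carboxylic acid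
Conditions: tris(dimethylamino)sulfonium difluorotrimethylsilicate (TASF), DMF, 0 °C → rt; aq NH4Cl
Reagents that add atoms: none
Why: Fluoride-mediated global desilylation cleaves both silyl ethers and fragments the 2-(trimethylsilyl)ethyl ester under near-neutral conditions that spare the lactone, the ester link and the stereocentre next to the lactone carbonyl.

**Compound list**
1 | isovaleraldehyde (3-methylbutanal) | CC(C)CC=O | starting material
2 | methyl vinyl ketone (but-3-en-2-one) | CC(=O)C=C | starting material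
3 | (2R)-5-oxo-2-(propan-2-yl)hexanal (not isolated) | CC(C)[C@H](C=O)CCC(C)=O | intermediate
4 | (4R)-4-(propan-2-yl)cyclohex-2-en-1-one, (R)-cryptone | CC(C)[C@H]1CCC(=O)C=C1 | intermediate
5 | (4R)-1-(hydroxymethyl)-4-(propan-2-yl)cyclohex-2-en-1-ol, both C1 epimers | CC(C)[C@H]1CCC(O)(CO)C=C1 | intermediate
6 | (4R)-1-({[tert-butyl(dimethyl)silyl]oxy}methyl)-4-(propan-2-yl)cyclohex-2-en-1-ol, both C1 epimers | CC(C)[C@H]1CCC(O)(CO[Si](C)(C)C(C)(C)C)C=C1 | intermediate
7 | (6R)-3-({[tert-butyl(dimethyl)silyl]oxy}methyl)-6-(propan-2-yl)cyclohex-2-en-1-one | CC(C)[C@H]1CCC(CO[Si](C)(C)C(C)(C)C)=CC1=O | intermediate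
8 | (1R,6R)-3-({[tert-butyl(dimethyl)silyl]oxy}methyl)-6-(propan-2-yl)cyclohex-2-en-1-ol, OH trans to isopropyl | CC(C)[C@H]1CCC(CO[Si](C)(C)C(C)(C)C)=C[C@@H]1O | intermediate
9 | methyl (1R,6R)-3-({[tert-butyl(dimethyl)silyl]oxy}methyl)-6-(propan-2-yl)cyclohex-2-en-1-yl carbonate | CC(C)[C@H]1CCC(CO[Si](C)(C)C(C)(C)C)=C[C@@H]1OC(=O)OC | intermediate
10 | tert-butyl(dimethyl)(prop-2-yn-1-yloxy)silane | C#CCO[Si](C)(C)C(C)(C)C | starting material
11 | lithium 3-{[tert-butyl(dimethyl)silyl]oxy}prop-1-yn-1-ide, LiC≡CCH2OTBS (not isolated) | [Li]C#CCO[Si](C)(C)C(C)(C)C | intermediate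
12 | (3-{[tert-butyl(dimethyl)silyl]oxy}prop-1-yn-1-yl)zinc chloride, ClZnC≡CCH2OTBS (not isolated) | Cl[Zn]C#CCO[Si](C)(C)C(C)(C)C | intermediate
13 | tert-butyl({(3S,4R)-3-[3-({tert-butyl(dimethyl)silyl}oxy)prop-1-yn-1-yl]-4-(propan-2-yl)cyclohex-1-en-1-yl}methoxy)dimethylsilane, alkynyl cis to isopropyl | CC(C)[C@H]1CCC(CO[Si](C)(C)C(C)(C)C)=C[C@H]1C#CCO[Si](C)(C)C(C)(C)C | intermediate
14 | tributyl{(1E)-3-{[tert-butyl(dimethyl)silyl]oxy}-1-[(1S,6R)-3-({[tert-butyl(dimethyl)silyl]oxy}methyl)-6-(propan-2-yl)cyclohex-2-en-1-yl]prop-1-en-2-yl}stannane | CC(C)[C@H]1CCC(CO[Si](C)(C)C(C)(C)C)=C[C@H]1/C=C(\CO[Si](C)(C)C(C)(C)C)[Sn](CCCC)(CCCC)CCCC | intermediate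
15 | alkenyllithium from 14, lithium in place of tributyltin, ring cis to CH2OTBS (not isolated) | CC(C)[C@H]1CCC(CO[Si](C)(C)C(C)(C)C)=C[C@H]1/C=C(\CO[Si](C)(C)C(C)(C)C)[Li] | intermediate
16 | (2E)-2-({[tert-butyl(dimethyl)silyl]oxy}methyl)-3-[(1S,6R)-3-({[tert-butyl(dimethyl)silyl]oxy}methyl)-6-(propan-2-yl)cyclohex-2-en-1-yl]prop-2-enoic acid | CC(C)[C@H]1CCC(CO[Si](C)(C)C(C)(C)C)=C[C@H]1/C=C(\CO[Si](C)(C)C(C)(C)C)C(=O)O | intermediate
17 | (2S)-5-oxo-2-(propan-2-yl)hexanal (not isolated) | CC(C)[C@@H](C=O)CCC(C)=O | intermediate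
18 | (4S)-4-(propan-2-yl)cyclohex-2-en-1-one, (S)-cryptone | CC(C)[C@@H]1CCC(=O)C=C1 | intermediate
19 | Rawal's diene, (1E)-3-{[tert-butyl(dimethyl)silyl]oxy}-N,N-dimethylbuta-1,3-dien-1-amine | CN(C)/C=C/C(=C)O[Si](C)(C)C(C)(C)C | starting material
20 | (4S,4aS,8S,8aR)-6-{[tert-butyl(dimethyl)silyl]oxy}-8-(dimethylamino)-4-(propan-2-yl)-3,4,4a,5,8,8a-hexahydronaphthalen-1(2H)-one, cis-fused, ring-fusion hydrogens on the isopropyl face | CC(C)[C@@H]1CCC(=O)[C@H]2[C@@H](N(C)C)C=C(O[Si](C)(C)C(C)(C)C)C[C@@H]12 | intermediate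
21 | 1,2-adduct of 20: 1-hydroxy-1-(hydroxymethyl) compound with silyl enol ether and dimethylamino group intact, CH2OH anti to the C8a–C8 bond (not isolated) | OC[C@@]1(O)CC[C@@H](C(C)C)[C@@H]2CC(O[Si](C)(C)C(C)(C)C)=C[C@H](N(C)C)[C@@H]21 | intermediate
22 | (4aS,5R,8S,8aS)-5-hydroxy-5-(hydroxymethyl)-8-(propan-2-yl)-4a,5,6,7,8,8a-hexahydronaphthalen-2(1H)-one, cis-fused | OC[C@@]1(O)CC[C@@H](C(C)C)[C@@H]2CC(=O)C=C[C@@H]21 | intermediate
23 | acetonide of 22: 5-O and 5-CH2O joined as a 2,2-dimethyl-1,3-dioxolane spiro at C5, stereocentres as in 22 | CC1(C)OC[C@@]2(O1)CC[C@@H](C(C)C)[C@@H]3CC(=O)C=C[C@@H]32 | intermediate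
24 | lithium dienolate of 23, C1=C2(OLi) and C3=C4 (not isolated) | CC1(C)OC[C@@]2(O1)CC[C@@H](C(C)C)[C@@H]3C=C(O[Li])C=C[C@@H]32 | intermediate
25 | dienyl triflate: 2-{[(trifluoromethyl)sulfonyl]oxy}-4a,5,6,7,8,8a-hexahydronaphthalene with C1=C2 and C3=C4, 8-isopropyl and the C5 spiro-acetonide, stereocentres as in 23 | CC1(C)OC[C@@]2(O1)CC[C@@H](C(C)C)[C@@H]3C=C(OS(=O)(=O)C(F)(F)F)C=C[C@@H]32 | intermediate
26 | 2-(trimethylsilyl)ethyl 4a,5,6,7,8,8a-hexahydronaphthalene-2-carboxylate with C1=C2 and C3=C4, 8-isopropyl and the C5 spiro-acetonide, stereocentres as in 23 | CC1(C)OC[C@@]2(O1)CC[C@@H](C(C)C)[C@@H]3C=C(C(=O)OCC[Si](C)(C)C)C=C[C@@H]32 | intermediate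
27 | secondary ozonide (1,2,4-trioxolane) across the former C3=C4 bond of 26 (not isolated) | CC1(C)OC[C@@]2(O1)CC[C@@H](C(C)C)[C@@H]3C=C(C(=O)OCC[Si](C)(C)C)C4OOC(O4)[C@@H]32 | intermediate
28 | 2-(trimethylsilyl)ethyl (2E)-2-formyl-3-[6-formyl-2,2-dimethyl-8-(propan-2-yl)-1,3-dioxaspiro[4.5]decan-7-yl]prop-2-enoate, ring cis to CHO across C=C, ring stereocentres as in 23 | CC1(C)OC[C@@]2(O1)CC[C@@H](C(C)C)[C@H](/C=C(\C=O)C(=O)OCC[Si](C)(C)C)[C@@H]2C=O | intermediate
29 | acetonide of 30: cis-fused seven-membered lactone with 9-O and 9-CH2O joined as a spiro-dioxolane, 2-(trimethylsilyl)ethyl ester, stereocentres as in 30 | CC1(C)OC[C@@]2(O1)CC[C@@H](C(C)C)[C@@H]3C=C(C(=O)OCC[Si](C)(C)C)COC(=O)[C@@H]32 | intermediate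
30 | 2-(trimethylsilyl)ethyl (5aR,6S,9R,9aS)-9-hydroxy-9-(hydroxymethyl)-1-oxo-6-(propan-2-yl)-1,3,5a,6,7,8,9,9a-octahydro-2-benzoxepine-4-carboxylate | OC[C@@]1(O)CC[C@@H](C(C)C)[C@@H]2C=C(C(=O)OCC[Si](C)(C)C)COC(=O)[C@@H]21 | intermediate
31 | ester of 30 (primary OH) with acid 16; two TBS ethers and the 2-(trimethylsilyl)ethyl ester still in place | CC(C)[C@H]1CCC(CO[Si](C)(C)C(C)(C)C)=C[C@H]1/C=C(\CO[Si](C)(C)C(C)(C)C)C(=O)OC[C@@]1(O)CC[C@@H](C(C)C)[C@@H]2C=C(C(=O)OCC[Si](C)(C)C)COC(=O)[C@@H]21 | intermediate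
32 | CNP0361406.7, (5aR,6S,9R,9aS)-9-hydroxy-9-{[((2E)-2-(hydroxymethyl)-3-[(1S,6R)-3-(hydroxymethyl)-6-(propan-2-yl)cyclohex-2-en-1-yl]prop-2-enoyl)oxy]methyl}-1-oxo-6-(propan-2-yl)-1,3,5a,6,7,8,9,9a-octahydro-2-benzoxepine-4-carboxylic acid | CC(C)[C@H]1CCC(CO)=C[C@H]1/C=C(\CO)C(=O)OC[C@@]1(O)CC[C@@H](C(C)C)[C@@H]2C=C(C(=O)O)COC(=O)[C@@H]21 | target

**Totals and risks**

Total step count: 20. Longest linear sequence: 11 steps (steps 10 to 20; equally steps 1 to 9 followed by 19 and 20).

The three steps most likely to fail: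

Step 17, the new crossed Tishchenko lactonisation, is the least certain. Its regiochemistry rests on the saturated aldehyde being the hydride donor; oxa-Michael addition to the formylacrylate, epimerisation next to the saturated aldehyde, or intermolecular ester formation could intervene. The fallback uses known chemistry, sets out from dialdehyde 28 and comes back at lactone 29. NaBH4 with CeCl3·7H2O in MeOH at −78 °C reduces only the conjugated aldehyde, because the saturated one is masked as its hemiacetal under these conditions, and gives hydroxy aldehyde F1. Pinnick oxidation (NaClO2, NaH2PO4, 2-methylbut-2-ene, tBuOH/H2O) then gives hydroxy acid F2. Shiina lactonisation (MNBA, DMAP, CH2Cl2, high dilution) closes the seven-membered ring to 29.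

Step 7, the stereoinvertive allyl–alkynyl coupling, requires palladium to ionise the carbonate on the face next to the isopropyl group. Slow transmetalation could divert the allyl complex to diene by β-hydride loss or to the wrong allyl terminus. The fallback sets out from allylic alcohol 8 and comes back at enyne 13, and replaces the organozinc transmetalation by an intramolecular decarboxylative coupling. Lithium alkynide 11 is carboxylated with CO2 to 4-{[tert-butyl(dimethyl)silyl]oxy}but-2-ynoic acid F3. Alcohol 8 is esterified with it (DCC, DMAP) to alkynoate ester F4. Heating F4 with Pd(PPh3)4 in toluene at 80 °C ionises the ester, the palladium-bound alkynoate loses CO2, and the alkynyl group is delivered from the metal with the same net inversion to give 13.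

Step 11, the thermal Diels–Alder reaction of a β-hindered cyclohexenone, may be too slow before the aminodiene decomposes. The fallback sets out from (S)-cryptone 18 and comes back at enone diol 22, and switches to a Lewis-acid-activated cycloaddition with a simpler diene followed by a later dehydrogenation. Methyl vinyl ketone 2 is converted with TBSOTf and Et3N into tert-butyl(buta-1,3-dien-2-yloxy)dimethylsilane F5. AlBr3/AlMe3-promoted cycloaddition of F5 with 18 (toluene, −20 °C; anti to isopropyl, silyloxy carbon para to the ketone-bearing carbon) gives silyl enol ether ketone F6. Addition of dilithiated methanol as in step 12, but with a neutral NH4Cl quench, gives silyl enol ether diol F7. Saegusa–Ito oxidation with Pd(OAc)2 in MeCN dehydrogenates the regiodefined silyl enol ether to enone 22.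

**Further compounds**
F1 | step 17 | 2-(trimethylsilyl)ethyl (2E)-3-[6-formyl-2,2-dimethyl-8-(propan-2-yl)-1,3-dioxaspiro[4.5]decan-7-yl]-2-(hydroxymethyl)prop-2-enoate, stereocentres as in 28 | CC1(C)OC[C@@]2(O1)CC[C@@H](C(C)C)[C@H](/C=C(\CO)C(=O)OCC[Si](C)(C)C)[C@@H]2C=O
F2 | step 17 | 7-[(1E)-2-(hydroxymethyl)-3-oxo-3-[2-(trimethylsilyl)ethoxy]prop-1-en-1-yl]-2,2-dimethyl-8-(propan-2-yl)-1,3-dioxaspiro[4.5]decane-6-carboxylic acid, stereocentres as in 28 | CC1(C)OC[C@@]2(O1)CC[C@@H](C(C)C)[C@H](/C=C(\CO)C(=O)OCC[Si](C)(C)C)[C@@H]2C(=O)O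
F3 | step 7 | 4-{[tert-butyl(dimethyl)silyl]oxy}but-2-ynoic acid | O=C(O)C#CCO[Si](C)(C)C(C)(C)C
F4 | step 7 | (1R,6R)-3-({[tert-butyl(dimethyl)silyl]oxy}methyl)-6-(propan-2-yl)cyclohex-2-en-1-yl 4-{[tert-butyl(dimethyl)silyl]oxy}but-2-ynoate | CC(C)[C@H]1CCC(CO[Si](C)(C)C(C)(C)C)=C[C@@H]1OC(=O)C#CCO[Si](C)(C)C(C)(C)C
F5 | step 11 | tert-butyl(buta-1,3-dien-2-yloxy)dimethylsilane | C=CC(=C)O[Si](C)(C)C(C)(C)C
F6 | step 11 | cis-fused 6-{[tert-butyl(dimethyl)silyl]oxy}-4-(propan-2-yl)-3,4,4a,5,8,8a-hexahydronaphthalen-1(2H)-one, ring-fusion hydrogens on the isopropyl face | CC(C)[C@@H]1CCC(=O)[C@H]2CC=C(O[Si](C)(C)C(C)(C)C)C[C@@H]12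
F7 | step 11 | 1,2-adduct of F6: 1-hydroxy-1-(hydroxymethyl) compound with the silyl enol ether intact, carbinol configuration as in 22 | OC[C@@]1(O)CC[C@@H](C(C)C)[C@@H]2CC(O[Si](C)(C)C(C)(C)C)=CC[C@@H]21
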